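**Reading time.** Read elm and oak at 12 min, and ask how much product each has made by then.

| flask | starting material | coupling partner | free catalyst | impurity | temperature | remark | time |
|---|---|---|---|---|---|---|---|
| east | 0.066 M | 0.119 M | 4 mM | 0.78 mM | 35 °C | run made earlier |  |
| north-east | 0.066 M | 0.119 M | 4 mM | 2.1 mM | 50 °C | run made earlier |  |
| north-west | 0.066 M | 0.119 M | 4.5 mM | 1.5 mM | 35 °C | run made earlier |  |
| elm | 0.066 M | 0.119 M | 4.0 mM | 1.5 mM | 60 °C |  | 12 min |
| oak | 0.066 M | 0.119 M | 6.0 mM | 3.0 mM | 40 °C |  | 12 min |

- east (time / min: product / %, starting material / %): 1.33: 0.8, 97.8; 5.00: 1.9, 95.3; 8.00: 3.5, 93.5; 15.0: 7.8, 89.1; 20.0: 11.4, 86.9; 30.0: 16.8, 81.5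
- north-east (time / min: product / %, starting material / %): 2.00: 1.9, 97.3; 4.00: 4.3, 94.7; 6.00: 7.2, 91.9; 8.00: 8.5, 89.9; 10.0: 11.4, 87.0; 12.0: 13.1, 85.3
- north-west (time / min: product / %, starting material / %): 3.00: 0.3, 97.1; 6.00: 3.6, 95.6; 15.0: 7.1, 90.0; 20.0: 10.1, 87.3; 30.0: 15.4, 82.9

(scatter of a reading: 0.5 percentage points)

- which of the two ends with the higher amount of product, in percent of the starting material charged ("neither" if they lie within 2 percentage points) (elm / oak / neither)
- product at the end, in percent of the starting material charged, elm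
- product at the end, in percent of the starting material charged, oak

- the analysis behind the earlier runs scatters by 0.5 percentage points, standard deviation

**Working catalyst.** Compare the last readings of east and north-west, both at 30.0 min. North-west holds more free catalyst, 4.5 mM against 4 mM, yet gives less product, 15.4% against 16.8%, and it also holds more impurity. So suppose that each impurity removes one catalyst. Oak then keeps 3.00 mM of working catalyst, the free catalyst charged minus the impurity charged, and elm keeps 2.50 mM.

**Rate constant.** Divide the last product reading by its time and by the working catalyst. East reads 1.74 M⁻¹ min⁻¹ at 35 °C and north-west 1.71 M⁻¹ min⁻¹ at 35 °C, so carry east's figure forward. North-east reads 5.75 M⁻¹ min⁻¹ at 50 °C. Assuming a fixed factor per degree between east and north-east gives 2.59 M⁻¹ min⁻¹ for oak and 12.7 M⁻¹ min⁻¹ for elm.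

**The bracket.** For the upper figure, hold the rate at its start: constant times working catalyst times time gives 9.32% for oak and 38.2% for elm. For the lower figure, let the rate fall with the remaining starting material, a pseudo-first-order decay, which gives 8.90% for oak and 31.8% for elm. Elm's lower figure exceeds oak's upper one by 22 percentage points, beyond the margin of 2 points, so my reckoning says elm.

**The result.** The forecast also says elm, with 29% for elm, 2.8 points under my lower figure, and 8.8% for oak, 0.1 points under mine, and holds that “The impurity therefore appears to remove catalyst, roughly one-for-one”. The flask gives elm, with 32.6% for elm and 9.25% for oak, both inside the brackets.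

    starting material + free catalyst ⇌ catalyst intermediate A (K = 20.0 M⁻¹, k = 55.4 M⁻¹ min⁻¹, Ea = 58.0 kJ mol⁻¹, ΔH = −9.00 kJ mol⁻¹)
    catalyst intermediate A ⇌ catalyst intermediate B (K = 2.80, k = 2.97 min⁻¹, Ea = 77.0 kJ mol⁻¹, ΔH = −65.0 kJ mol⁻¹)
    coupling partner + catalyst intermediate B ⇌ catalyst intermediate C (K = 4.10 M⁻¹, k = 145 M⁻¹ min⁻¹, Ea = 60.0 kJ mol⁻¹, ΔH = −19.0 kJ mol⁻¹)
    catalyst intermediate C ⇌ free catalyst + product (K = 0.512 M, k = 25.9 min⁻¹, Ea = 80.0 kJ mol⁻¹, ΔH = 8.00 kJ mol⁻¹)
    free catalyst + impurity → spent catalyst (k = 31100 M⁻¹ min⁻¹, Ea = 36.0 kJ mol⁻¹)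
    (constants at 60 °C)

**Neighbour flask.** Take oak with 0.010 M of free catalyst and the same impurity. Its working catalyst is 7.00 mM, so oak's constant brackets the product between 19.6% and 21.8%. The neighbour gives 20.2%. From oak's 3.00 mM, free catalyst rises by a factor of 1.67, working catalyst by 2.33, and product by 2.18. In the neighbour, spent catalyst stands at 30.0% of the catalyst charged, which is 3.00 mM, with impurity at 0% of its charge and 74% of the starting material still unbound.

All runs were computed with made-up constants.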